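**Assumption:** the target has no stereocentre, so the route makes the achiral compound exactly as drawn; there is nothing to set or scramble.

**Retrosynthetic overview**
1. Target ⇐ hydroxide opening of 8-hydroxy-3-(11-hydroxyundecyl)-6-methoxyisocoumarin; the ring oxygen becomes the ketone oxygen and C1 becomes the carboxyl group.
2. That isocoumarin ⇐ lactone-carbonyl-directed C8–H hydroxylation of the 8-unsubstituted isocoumarin (key C–O bond, new method).
3. 8-Unsubstituted isocoumarin ⇐ 2-iodo-4-methoxybenzoic acid + tridec-12-yn-1-ol by coupling and 6-endo C–O ring closure (the O–C3 bond fixes the ketone position).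
4. Tridec-12-yn-1-ol ⇐ 11-bromoundecan-1-ol + lithium acetylide.
5. Rings: the benzene ring is bought; the only ring made is the pyranone (step 2), which is opened again in step 4.

**Route**

Step 1
Reactants: 1 11-bromoundecan-1-ol
Product: 2 tridec-12-yn-1-ol
Conditions: LiC≡CH·H2NCH2CH2NH2 (3 equiv), DMSO, 0 °C → rt; aq NH4Cl
Reagents that add atoms: lithium acetylide–ethylenediamine complex, [Li+].[C-]#C.NCCN
Why: SN2 alkylation of acetylide by the primary bromide; the excess reagent simply deprotonates the free OH, so no protecting group is needed and the alkyne stays terminal.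

Step 2
Reactants: 2 tridec-12-yn-1-ol; 3 2-iodo-4-methoxybenzoic acid
Product: 5 3-(11-hydroxyundecyl)-6-methoxy-1H-isochromen-1-one, via alkynylbenzoic acid 4 (not isolated)
Conditions: Pd(PPh3)4 (5 mol%), ZnCl2 (1 equiv), Et3N (5 equiv), DMF, 100 °C
Reagents that add atoms: none
Why: Domino Sonogashira-type coupling/6-endo-dig oxycyclisation of an o-iodobenzoic acid with a terminal alkyne (Pd/ZnCl2 conditions favour the isocoumarin over the 5-exo phthalide), which delivers the carboxyl oxygen to the alkyne carbon remote from the ring, i.e. the future ketone carbon.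

Step 3
Reactants: 5 3-(11-hydroxyundecyl)-6-methoxy-1H-isochromen-1-one
Product: 8 8-hydroxy-3-(11-hydroxyundecyl)-6-methoxy-1H-isochromen-1-one, via alkyl trifluoroacetate 6 (not isolated), via bis-trifluoroacetate 7 (not isolated)
Conditions: [RuCl2(p-cymene)]2 (5 mol%), PhI(OCOCF3)2 (1.5 equiv, added slowly), TFA/TFAA 3:1, 60 °C; then satd aq NaHCO3/THF, rt
Reagents that add atoms: [bis(trifluoroacetoxy)iodo]benzene, FC(F)(F)C(=O)OI(OC(=O)C(F)(F)F)c1ccccc1 (a trifluoroacetate oxygen becomes the C8 phenol oxygen); trifluoroacetic anhydride, O=C(OC(=O)C(F)(F)F)C(F)(F)F (trifluoroacetyl groups of 6 and 7 only, gone again in 8)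
Why: Proposed new method: lactone-carbonyl-directed peri C–H oxygenation of an isocoumarin. The C1=O oxygen is locked coplanar and syn to C8–H, so it binds the Ru(II) trifluoroacetate and carboxylate-assisted metalation gives a five-membered ruthenacycle at C8, the only C–H within reach. PIFA oxidises this to Ru(IV), and C–O reductive elimination gives the aryl trifluoroacetate, which is protected against over-oxidation and is cleaved in the work-up. The primary alcohol is masked in situ as its trifluoroacetate, and the ring carbonyl para to OMe keeps the arene from direct oxidation by PIFA. The closest known reaction type is Ru(II)-catalysed ester- and ketone-directed ortho C–H hydroxylation of benzoates and aryl ketones, including C5-hydroxylation of chromones; it has not been shown with an isocoumarin lactone as the directing group.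

Step 4
Reactants: 8 8-hydroxy-3-(11-hydroxyundecyl)-6-methoxy-1H-isochromen-1-one
Product: 9 2-hydroxy-6-(13-hydroxy-2-oxotridecyl)-4-methoxybenzoic acid
Conditions: LiOH·H2O (4 equiv), THF/H2O 1:1, rt → 40 °C; then 1 M HCl to pH 3 at 0 °C, EtOAc extraction, no heating
Reagents that add atoms: lithium hydroxide, [Li+].[OH-] (its oxygen becomes the carboxyl OH); water, O
Why: Saponification of the enol lactone: hydroxide attacks C1, and the released enolate tautomerises to the benzylic ketone, so the ring oxygen set in step 2 ends up as the ketone oxygen; cold, mild acidification avoids re-lactonisation.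

**Compound list**
1 | 11-bromoundecan-1-ol | OCCCCCCCCCCCBr | starting material
2 | tridec-12-yn-1-ol | OCCCCCCCCCCCC#C | intermediate
3 | 2-iodo-4-methoxybenzoic acid | COc1ccc(C(=O)O)c(I)c1 | starting material
4 | 2-(13-hydroxytridec-1-yn-1-yl)-4-methoxybenzoic acid | COc1ccc(C(=O)O)c(C#CCCCCCCCCCCCO)c1 | intermediate
5 | 3-(11-hydroxyundecyl)-6-methoxy-1H-isochromen-1-one | COc1ccc2C(=O)OC(CCCCCCCCCCCO)=Cc2c1 | intermediate
6 | 11-(6-methoxy-1-oxo-1H-isochromen-3-yl)undecyl trifluoroacetate | COc1ccc2C(=O)OC(CCCCCCCCCCCOC(=O)C(F)(F)F)=Cc2c1 | intermediate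
7 | 11-[6-methoxy-1-oxo-8-(trifluoroacetoxy)-1H-isochromen-3-yl]undecyl trifluoroacetate | COc1cc(OC(=O)C(F)(F)F)c2C(=O)OC(CCCCCCCCCCCOC(=O)C(F)(F)F)=Cc2c1 | intermediate
8 | 8-hydroxy-3-(11-hydroxyundecyl)-6-methoxy-1H-isochromen-1-one | COc1cc(O)c2C(=O)OC(CCCCCCCCCCCO)=Cc2c1 | intermediate
9 | 2-hydroxy-6-(13-hydroxy-2-oxotridecyl)-4-methoxybenzoic acid | COc1cc(O)c(C(=O)O)c(CC(=O)CCCCCCCCCCCO)c1 | target

**Totals**
Total step count: 4. Longest linear sequence: 4 (1 → 2 → 5 → 8 → 9); the aryl iodide 3 enters at step 2.

**Three steps most likely to fail**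

Step 3 (the proposed new method). The lactone may bind Ru too weakly, or PIFA may attack the C3=C4 enol-lactone double bond or the anisole ring instead. The fallback uses known chemistry and buys the C8 oxygen with the arene instead of installing it by C–H oxygenation; it sets out from alkyne 2 and comes back at 8. Purchased 2,4,6-trihydroxybenzoic acid F1 is condensed with acetone (TFAA/TFA) to 5,7-dihydroxy-2,2-dimethyl-4H-benzo[d][1,3]dioxin-4-one F2. The non-chelated 7-OH is methylated under Mitsunobu conditions (MeOH, DIAD, PPh3) to give 5-hydroxy-7-methoxy-2,2-dimethyl-4H-benzo[d][1,3]dioxin-4-one F3. Tf2O/pyridine then gives 7-methoxy-2,2-dimethyl-4-oxo-4H-benzo[d][1,3]dioxin-5-yl trifluoromethanesulfonate F4. Sonogashira coupling with 2 (PdCl2(PPh3)2, CuI, Et3N, DMF) gives 5-(13-hydroxytridec-1-yn-1-yl)-7-methoxy-2,2-dimethyl-4H-benzo[d][1,3]dioxin-4-one F5. Cationic gold(I) in wet solvent closes the acetonide carbonyl 6-endo onto the alkyne with loss of acetone, giving 8.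

Step 2. The 5-exo phthalide may compete with the 6-endo isocoumarin, and only the isocoumarin leads to the right ketone position. The fallback separates coupling from ring closure and closes an ester with a π-acid rather than a carboxylate under Pd; it sets out from 3 (with 2) and comes back at 5. MeI/K2CO3 gives methyl 2-iodo-4-methoxybenzoate F6. A standard Pd/Cu Sonogashira coupling with 2 at rt gives methyl 2-(13-hydroxytridec-1-yn-1-yl)-4-methoxybenzoate F7. Ph3PAuCl/AgOTf in wet DCE then effects 6-endo-dig cyclisation of the ester with loss of methanol to give 5.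

Step 4. The chelated phenoxide slows lactone opening, and the keto acid may re-close to the isocoumarin on acidification. The fallback unmasks the acid under neutral conditions with no acidic work-up; it sets out from 8 and comes back at 9. Sodium allyloxide in allyl alcohol opens the lactone to allyl 2-hydroxy-6-(13-hydroxy-2-oxotridecyl)-4-methoxybenzoate F8. Pd(PPh3)4/morpholine in THF at rt then removes the allyl group to give 9.

**Further compounds**
F1 | step 3 | 2,4,6-trihydroxybenzoic acid | O=C(O)c1c(O)cc(O)cc1O
F2 | step 3 | 5,7-dihydroxy-2,2-dimethyl-4H-benzo[d][1,3]dioxin-4-one | CC1(C)OC(=O)c2c(O)cc(O)cc2O1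
F3 | step 3 | 5-hydroxy-7-methoxy-2,2-dimethyl-4H-benzo[d][1,3]dioxin-4-one | COc1cc(O)c2C(=O)OC(C)(C)Oc2c1
F4 | step 3 | 7-methoxy-2,2-dimethyl-4-oxo-4H-benzo[d][1,3]dioxin-5-yl trifluoromethanesulfonate | COc1cc(OS(=O)(=O)C(F)(F)F)c2C(=O)OC(C)(C)Oc2c1
F5 | step 3 | 5-(13-hydroxytridec-1-yn-1-yl)-7-methoxy-2,2-dimethyl-4H-benzo[d][1,3]dioxin-4-one | COc1cc(C#CCCCCCCCCCCCO)c2C(=O)OC(C)(C)Oc2c1
F6 | step 2 | methyl 2-iodo-4-methoxybenzoate | COC(=O)c1ccc(OC)cc1I
F7 | step 2 | methyl 2-(13-hydroxytridec-1-yn-1-yl)-4-methoxybenzoate | COC(=O)c1ccc(OC)cc1C#CCCCCCCCCCCCO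
F8 | step 4 | allyl 2-hydroxy-6-(13-hydroxy-2-oxotridecyl)-4-methoxybenzoate | COc1cc(O)c(C(=O)OCC=C)c(CC(=O)CCCCCCCCCCCO)c1
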